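**Retrosynthetic overview**

1. Naamidine F (25) ⇐ oxidation of hydroquinone 24 ⇐ C–N condensation of the 2-aminoimidazole hydroquinone 19 with 1-methylparabanic acid 22; the hydroquinone serves as the redox-protected quinone and the dione ring arrives preformed.
2. Six-membered carbocycle ⇐ thermal ring expansion of the 4-alkenyl-4-hydroxycyclobutenone 15: 4π opening to a dienylketene, then 6π closure joining the ketene carbon (the future C=O next to C–OMe) to the alkene =CH2 (the future ring CH). 15 ⇐ dimethyl squarate 13 + the alkenyllithium from 2-bromoallyl imidazole 12.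
3. Enabling feature: in the quinone ring the sequence O=C–C(OMe)=C(OMe)–C=O is the four-carbon skeleton of squaric acid at the right oxidation level. The other two ring atoms, C(CH2–imidazolyl) and the unsubstituted CH, are a 1,1-disubstituted vinyl group with a free terminus.
4. Imidazole ring ⇐ α-(methylamino) ketone 10 + cyanamide; ketone 8 ⇐ Weinreb amide 5 + 4-methoxybenzylmagnesium chloride; amino acid skeleton ⇐ sarcosine ester enolate + 2,3-dibromopropene.
5. Order of ring formation: imidazole (step 4), carbocycle (step 7), imidazolidinetrione (made in step 9, attached in step 10).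

Key step: step 7

Remark: the target is achiral; every stereocenter that appears on the way (in 4, 5, 7, 8, 10 and 15) is racemic and is erased later, and the amidine C=N of 12 to 18 is drawn as the stable E isomer.

**Route**

Step 1
Reactants: 1 methyl N-(tert-butoxycarbonyl)-N-methylglycinate; 2 2,3-dibromopropene
Product: 4 methyl 4-bromo-2-[(tert-butoxycarbonyl)(methyl)amino]pent-4-enoate (racemic), via lithium enolate 3 (not isolated)
Conditions: LiN(SiMe3)2, THF, −78 °C; then 2, −78 → −20 °C
Reagents that add atoms: none
Why: Enolate alkylation of an N-Boc-N-alkylglycine ester by SN2 at the allylic CH2Br of 2 (the vinylic bromide is inert) should give 4, whose new stereocenter forms racemic and later becomes sp2 carbon C5 of the imidazole.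

Step 2
Reactants: 4 methyl 4-bromo-2-[(tert-butoxycarbonyl)(methyl)amino]pent-4-enoate
Product: 5 tert-butyl N-{4-bromo-1-[methoxy(methyl)amino]-1-oxopent-4-en-2-yl}-N-methylcarbamate (racemic)
Conditions: MeNH(OMe)·HCl, i-PrMgCl, THF, −20 → 0 °C
Reagents that add atoms: N,O-dimethylhydroxylamine hydrochloride, CNOC.Cl
Why: Direct aminolysis of the methyl ester by the chloromagnesium amide of N,O-dimethylhydroxylamine (Weinreb amide formation) should proceed at a temperature where an unactivated alkenyl bromide does not undergo halogen–magnesium exchange.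

Step 3
Reactants: 5 tert-butyl N-{4-bromo-1-[methoxy(methyl)amino]-1-oxopent-4-en-2-yl}-N-methylcarbamate; 6 4-methoxybenzylmagnesium chloride
Product: 8 tert-butyl N-[5-bromo-1-(4-methoxyphenyl)-2-oxohex-5-en-3-yl]-N-methylcarbamate (racemic), via magnesium chelate 7 (not isolated)
Conditions: THF, 0 °C; then 1 M HCl, 0 °C
Reagents that add atoms: none
Why: In this Weinreb ketone synthesis the benzylic Grignard reagent adds once and chelate 7 holds the tetrahedral adduct until the quench, so the ketone should form without over-addition.

Step 4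
Reactants: 8 tert-butyl N-[5-bromo-1-(4-methoxyphenyl)-2-oxohex-5-en-3-yl]-N-methylcarbamate; 9 cyanamide
Product: 11 5-(2-bromoprop-2-en-1-yl)-4-(4-methoxybenzyl)-1-methyl-1H-imidazol-2-amine, via aminoketone salt 10 (not isolated)
Conditions: 4 M HCl, dioxane, rt; evaporate; then 9, H2O–EtOH, pH 4.5, 90 °C; aq. NaOH
Reagents that add atoms: none
Why: Acidolysis of the Boc group gives the α-(methylamino) ketone salt, which adds to cyanamide to form an N-methylguanidine that cyclodehydrates onto the ketone (cyanamide route to 2-aminoimidazoles), so that the N-methyl nitrogen becomes N1 and the carbon bearing the bromoallyl group becomes C5 without regiochemical ambiguity.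

Step 5
Reactants: 11 5-(2-bromoprop-2-en-1-yl)-4-(4-methoxybenzyl)-1-methyl-1H-imidazol-2-amine
Product: 12 (E)-N'-[5-(2-bromoprop-2-en-1-yl)-4-(4-methoxybenzyl)-1-methyl-1H-imidazol-2-yl]-N,N-dimethylformimidamide
Conditions: Me2NCH(OMe)2, toluene, 80 °C
Reagents that add atoms: N,N-dimethylformamide dimethyl acetal, COC(OC)N(C)C
Why: Condensation of the exocyclic primary amino group with the amide acetal (amidine protection) removes both N–H protons and gives a group that tolerates organolithium reagents at low temperature.

Step 6
Reactants: 12 (E)-N'-[5-(2-bromoprop-2-en-1-yl)-4-(4-methoxybenzyl)-1-methyl-1H-imidazol-2-yl]-N,N-dimethylformimidamide; 13 dimethyl squarate (3,4-dimethoxycyclobut-3-ene-1,2-dione)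
Product: 15 4-[3-(2-{[(E)-(dimethylamino)methylidene]amino}-4-(4-methoxybenzyl)-1-methyl-1H-imidazol-5-yl)prop-1-en-2-yl]-4-hydroxy-2,3-dimethoxycyclobut-2-en-1-one (racemic), via alkenyllithium 14 (not isolated)
Conditions: tert-butyllithium (2.1 equiv), THF, −78 °C; then cannulate into 13, THF, −78 °C; aq. NH4Cl, −78 °C
Reagents that add atoms: none
Why: Bromine–lithium exchange at −78 °C should outrun deprotonation and attack on the amidine, and alkenyllithium reagents add 1,2 to one of the two equivalent carbonyl groups of dimethyl squarate (squarate ester addition) to give the 4-alkenyl-4-hydroxycyclobutenone, whose carbinol center forms racemic and is erased in step 7.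

Step 7
Reactants: 15 4-[3-(2-{[(E)-(dimethylamino)methylidene]amino}-4-(4-methoxybenzyl)-1-methyl-1H-imidazol-5-yl)prop-1-en-2-yl]-4-hydroxy-2,3-dimethoxycyclobut-2-en-1-one
Product: 18 (E)-N'-[5-(2,5-dihydroxy-3,4-dimethoxybenzyl)-4-(4-methoxybenzyl)-1-methyl-1H-imidazol-2-yl]-N,N-dimethylformimidamide, via dienylketene 16 (not isolated), via cyclohexadienone 17 (not isolated)
Conditions: p-xylene (0.01 M, degassed), 138 °C, Ar
Reagents that add atoms: none
Why: Heating opens the cyclobutenone by conrotatory 4π electrocyclic cleavage of the C1–C4 bond to (Z)-dienylketene 16, whose ketene carbon then bonds to the unsubstituted =CH2 terminus in a thermal disrotatory 6π electrocyclization to cyclohexadienone 17, and enolization gives hydroquinone 18, so that the ring bond between the future quinone CH and the carbonyl carbon next to C–OMe is the one made in the closure. The closest known reaction type is the thermal ring expansion of 4-alkenyl-4-hydroxycyclobutenones derived from squarate esters (Moore rearrangement), as in the conversion of the 2-propenyl adduct of dimethyl squarate into 2,3-dimethoxy-5-methylhydroquinone. The six-membered carbocycle is closed in a pericyclic 6π mode (four ring carbons from the squarate, two from the alkenyl group), not by an ionic cyclization. No stereocenter is formed, since the sp3 carbon of 17 is lost on enolization and the racemic carbinol carbon of 15 becomes aromatic. The selectivity needed is torquoselectivity in the ring opening, and the electron-donating C4 hydroxyl secures it by rotating outward, which turns the alkenyl group inward next to the ketene so that electrocyclization wins over lactonization, while the 1,1-disubstituted alkene offers a single terminus and so places the CH2–imidazolyl group beside the former carbinol carbon. High dilution and exclusion of oxygen should keep the ketene from intermolecular capture by hydroxyl or amidine groups and keep the electron-rich hydroquinone from oxidizing.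

Step 8
Reactants: 18 (E)-N'-[5-(2,5-dihydroxy-3,4-dimethoxybenzyl)-4-(4-methoxybenzyl)-1-methyl-1H-imidazol-2-yl]-N,N-dimethylformimidamide
Product: 19 2-{[2-amino-4-(4-methoxybenzyl)-1-methyl-1H-imidazol-5-yl]methyl}-5,6-dimethoxybenzene-1,4-diol
Conditions: 2 M HCl, EtOH (degassed), 70 °C, Ar; then aq. NaHCO3, Na2S2O4
Reagents that add atoms: none
Why: Acid hydrolysis of the N,N-dimethylformamidine (amidine deprotection) should free the 2-amino group while the hydroquinone, which resists autoxidation in acid, is untouched, and dithionite in the bicarbonate work-up keeps the product reduced.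

Step 9
Reactants: 20 N-methylurea; 21 oxalyl chloride
Product: 22 1-methylimidazolidine-2,4,5-trione (1-methylparabanic acid)
Conditions: THF, 0 °C → reflux
Reagents that add atoms: none
Why: Double N-acylation of the urea by oxalyl chloride closes the five-membered trione ring (parabanic acid synthesis from a urea and oxalyl chloride).

Step 10
Reactants: 19 2-{[2-amino-4-(4-methoxybenzyl)-1-methyl-1H-imidazol-5-yl]methyl}-5,6-dimethoxybenzene-1,4-diol; 22 1-methylimidazolidine-2,4,5-trione
Product: 25 naamidine F, via bis(trimethylsilyl) ether 23 (not isolated), via hydroquinone 24 (not isolated)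
Conditions: MeC(OSiMe3)=NSiMe3 (BSA), MeCN, 80 °C, Ar; then MeOH, rt; then PhI(OAc)2, 0 °C
Reagents that add atoms: none
Why: BSA turns the N–H of 22 into a silyl imidate whose C4 is attacked by the exocyclic amino group with loss of silanol (the silyl-activated parabanic acid condensation that converts naamine-type 2-aminoimidazoles into naamidines) while both phenols are masked as silyl ethers, after which methanolysis returns hydroquinone 24 and the trivalent iodine reagent should oxidize it to the quinone (hydroquinone oxidation) much faster than it touches the acylated aminoimidazole.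

**Compound list**

1 | methyl N-(tert-butoxycarbonyl)-N-methylglycinate | COC(=O)CN(C)C(=O)OC(C)(C)C | starting material
2 | 2,3-dibromopropene | C=C(Br)CBr | starting material
3 | lithium enolate of 1 (formed in the flask; double-bond geometry immaterial) | COC(O[Li])=CN(C)C(=O)OC(C)(C)C | intermediate
4 | methyl 4-bromo-2-[(tert-butoxycarbonyl)(methyl)amino]pent-4-enoate (racemic) | COC(=O)C(CC(Br)=C)N(C)C(=O)OC(C)(C)C | intermediate
5 | tert-butyl N-{4-bromo-1-[methoxy(methyl)amino]-1-oxopent-4-en-2-yl}-N-methylcarbamate (racemic) | CON(C)C(=O)C(CC(Br)=C)N(C)C(=O)OC(C)(C)C | intermediate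
6 | 4-methoxybenzylmagnesium chloride (THF solution) | COc1ccc(C[Mg]Cl)cc1 | starting material
7 | chloromagnesium alkoxide of the tetrahedral Weinreb adduct (formed in the flask; diastereomer mixture) | COc1ccc(CC(O[Mg]Cl)(N(C)OC)C(CC(Br)=C)N(C)C(=O)OC(C)(C)C)cc1 | intermediate
8 | tert-butyl N-[5-bromo-1-(4-methoxyphenyl)-2-oxohex-5-en-3-yl]-N-methylcarbamate (racemic) | COc1ccc(CC(=O)C(CC(Br)=C)N(C)C(=O)OC(C)(C)C)cc1 | intermediate
9 | cyanamide | NC#N | starting material
10 | 5-bromo-1-(4-methoxyphenyl)-3-(methylamino)hex-5-en-2-one (formed in the flask and held as its hydrochloride; free base drawn; racemic) | COc1ccc(CC(=O)C(CC(Br)=C)NC)cc1 | intermediate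
11 | 5-(2-bromoprop-2-en-1-yl)-4-(4-methoxybenzyl)-1-methyl-1H-imidazol-2-amine | COc1ccc(Cc2nc(N)n(C)c2CC(Br)=C)cc1 | intermediate
12 | (E)-N'-[5-(2-bromoprop-2-en-1-yl)-4-(4-methoxybenzyl)-1-methyl-1H-imidazol-2-yl]-N,N-dimethylformimidamide | COc1ccc(Cc2nc(/N=C/N(C)C)n(C)c2CC(Br)=C)cc1 | intermediate
13 | dimethyl squarate (3,4-dimethoxycyclobut-3-ene-1,2-dione) | COC1=C(OC)C(=O)C1=O | starting material
14 | alkenyllithium from 12 (lithium in place of bromine; formed in the flask) | COc1ccc(Cc2nc(/N=C/N(C)C)n(C)c2CC(=C)[Li])cc1 | intermediate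
15 | 4-[3-(2-{[(E)-(dimethylamino)methylidene]amino}-4-(4-methoxybenzyl)-1-methyl-1H-imidazol-5-yl)prop-1-en-2-yl]-4-hydroxy-2,3-dimethoxycyclobut-2-en-1-one (racemic) | COc1ccc(Cc2nc(/N=C/N(C)C)n(C)c2CC(=C)C3(O)C(OC)=C(OC)C3=O)cc1 | intermediate
16 | (3Z)-4-hydroxy-2,3-dimethoxy-5-[(imidazol-5-yl)methyl]hexa-1,3,5-trien-1-one with the imidazole substituents of 12 (dienylketene; formed in the flask) | COc1ccc(Cc2nc(/N=C/N(C)C)n(C)c2CC(=C)/C(O)=C(OC)\C(OC)=C=O)cc1 | intermediate
17 | 4-hydroxy-2,3-dimethoxy-5-[(imidazol-5-yl)methyl]cyclohexa-2,4-dien-1-one with the imidazole substituents of 12 (formed in the flask) | COc1ccc(Cc2nc(/N=C/N(C)C)n(C)c2CC3=C(O)C(OC)=C(OC)C(=O)C3)cc1 | intermediate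
18 | (E)-N'-[5-(2,5-dihydroxy-3,4-dimethoxybenzyl)-4-(4-methoxybenzyl)-1-methyl-1H-imidazol-2-yl]-N,N-dimethylformimidamide | COc1ccc(Cc2nc(/N=C/N(C)C)n(C)c2Cc3cc(O)c(OC)c(OC)c3O)cc1 | intermediate
19 | 2-{[2-amino-4-(4-methoxybenzyl)-1-methyl-1H-imidazol-5-yl]methyl}-5,6-dimethoxybenzene-1,4-diol | COc1ccc(Cc2nc(N)n(C)c2Cc3cc(O)c(OC)c(OC)c3O)cc1 | intermediate
20 | N-methylurea | CNC(N)=O | starting material
21 | oxalyl chloride | O=C(Cl)C(=O)Cl | starting material
22 | 1-methylimidazolidine-2,4,5-trione (1-methylparabanic acid) | CN1C(=O)NC(=O)C1=O | intermediate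
23 | O,O'-bis(trimethylsilyl) ether of 24 (formed in the flask) | COc1ccc(Cc2nc(NC3=NC(=O)N(C)C3=O)n(C)c2Cc4cc(O[Si](C)(C)C)c(OC)c(OC)c4O[Si](C)(C)C)cc1 | intermediate
24 | 4-{[5-(2,5-dihydroxy-3,4-dimethoxybenzyl)-4-(4-methoxybenzyl)-1-methyl-1H-imidazol-2-yl]amino}-1-methyl-1H-imidazole-2,5-dione (hydroquinone of naamidine F; formed in the flask) | COc1ccc(Cc2nc(NC3=NC(=O)N(C)C3=O)n(C)c2Cc4cc(O)c(OC)c(OC)c4O)cc1 | intermediate
25 | naamidine F | COC1=C(OC)C(=O)C(Cc2c(Cc3ccc(OC)cc3)nc(NC3=NC(=O)N(C)C3=O)n2C)=CC1=O | target

**Count and risks**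

Total step count: 10. Longest linear sequence: 9 steps (steps 1 to 8, then 10); step 9 is a one-step side branch.

Steps most likely to fail:

Step 6. What may go wrong: the alkenyllithium is consumed by proton transfer from the doubly activated CH2 groups that flank the imidazole, or tert-butyllithium adds to the amidine carbon before the exchange is complete, so that reduced alkene forms in place of adduct 15. The fallback sets out from 12 and replaces the alkenyl anion by an acetylide. n-Bu4NF in DMF at 60 °C should eliminate HBr from the 2-bromoalkene to give the terminal alkyne F1. LiN(i-Pr)2 in THF at −78 °C converts it into the far less basic lithium acetylide F2, which adds to 13 to give the 4-alkynyl-4-hydroxycyclobutenone F3. Heating F3 in MeCN or toluene (80–110 °C) triggers the alkynyl version of the squarate ring expansion (enynylketene, closure to a diradical at the carbon bearing the CH2–imidazolyl group, transfer of the hydroxyl hydrogen to carbon) and should give the amidine-protected quinone F4 directly. Reduction with aqueous Na2S2O4 in EtOAc comes back to the route at 18.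

Step 7. What may go wrong: the dienylketene is captured by a hydroxyl group, either that of a second molecule of 15 or its own after loss of torquoselectivity (lactonization to a furanone), or hydroquinone 18 is oxidized in the hot solution and the resulting quinone degrades. The fallback sets out from 15 and moves the ring expansion into the silyl ether series. Me3SiCl and Et3N in CH2Cl2 give the trimethylsilyl ether F5, in which no free hydroxyl is present at the ketene stage and the silyloxy group still rotates outward. Thermolysis in p-xylene should then give the monosilylated hydroquinone F6, which is less prone to oxidation. F6 is submitted to the aqueous acid of step 8, which cleaves the silyl ether and the amidine together, and the route is rejoined at 19.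

Step 10. What may go wrong: incomplete silylation leaves phenolic oxygen open to acylation by the activated parabanic acid, the hydroquinone is oxidized during the hot condensation, or the final oxidant also attacks the acylaminoimidazole because three operations run in one flask on unpurified material. The fallback sets out from 19 and protects the hydroquinone durably. t-BuMe2SiCl and imidazole in DMF give the bis(tert-butyldimethylsilyl) ether F7 (silyl groups on nitrogen fall off on work-up). Condensation with 22 and BSA in toluene at 110 °C gives the protected naamidine F8, a stable compound that can be purified. n-Bu4NF and AcOH in THF at 0 °C then liberate hydroquinone 24, where the route is rejoined for the oxidation to 25.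

**Further compounds**

F1 | step 6 | (E)-N'-[4-(4-methoxybenzyl)-1-methyl-5-(prop-2-yn-1-yl)-1H-imidazol-2-yl]-N,N-dimethylformimidamide | COc1ccc(Cc2nc(/N=C/N(C)C)n(C)c2CC#C)cc1
F2 | step 6 | lithium acetylide of F1 | COc1ccc(Cc2nc(/N=C/N(C)C)n(C)c2CC#C[Li])cc1
F3 | step 6 | 4-[3-(2-{[(E)-(dimethylamino)methylidene]amino}-4-(4-methoxybenzyl)-1-methyl-1H-imidazol-5-yl)prop-1-yn-1-yl]-4-hydroxy-2,3-dimethoxycyclobut-2-en-1-one (racemic) | COc1ccc(Cc2nc(/N=C/N(C)C)n(C)c2CC#CC3(O)C(OC)=C(OC)C3=O)cc1
F4 | step 6 | (E)-N'-{5-[(4,5-dimethoxy-3,6-dioxocyclohexa-1,4-dien-1-yl)methyl]-4-(4-methoxybenzyl)-1-methyl-1H-imidazol-2-yl}-N,N-dimethylformimidamide | COc1ccc(Cc2nc(/N=C/N(C)C)n(C)c2CC3=CC(=O)C(OC)=C(OC)C3=O)cc1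
F5 | step 7 | 4-(trimethylsilyloxy) ether of 15 (racemic) | COc1ccc(Cc2nc(/N=C/N(C)C)n(C)c2CC(=C)C3(O[Si](C)(C)C)C(OC)=C(OC)C3=O)cc1
F6 | step 7 | (E)-N'-{5-[5-hydroxy-3,4-dimethoxy-2-(trimethylsilyloxy)benzyl]-4-(4-methoxybenzyl)-1-methyl-1H-imidazol-2-yl}-N,N-dimethylformimidamide | COc1ccc(Cc2nc(/N=C/N(C)C)n(C)c2Cc3cc(O)c(OC)c(OC)c3O[Si](C)(C)C)cc1
F7 | step 10 | 5-{2,5-bis[(tert-butyldimethylsilyl)oxy]-3,4-dimethoxybenzyl}-4-(4-methoxybenzyl)-1-methyl-1H-imidazol-2-amine | COc1ccc(Cc2nc(N)n(C)c2Cc3cc(O[Si](C)(C)C(C)(C)C)c(OC)c(OC)c3O[Si](C)(C)C(C)(C)C)cc1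
F8 | step 10 | O,O'-bis(tert-butyldimethylsilyl) ether of 24 | COc1ccc(Cc2nc(NC3=NC(=O)N(C)C3=O)n(C)c2Cc4cc(O[Si](C)(C)C(C)(C)C)c(OC)c(OC)c4O[Si](C)(C)C(C)(C)C)cc1
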